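**Retrosynthetic overview**

1. Target ⇐ prenyl group by cross-metathesis of a C13–C14 vinyl group; 3-OH and 9-OH ⇐ twofold allylic hydroxylation of a 4(19),10(18)-diene; C12 carbinol ⇐ allylboration of a lactol from a guaianolide-type 12,6-lactone.
2. Five- and seven-membered rings ⇐ one transannular C1–C5 bond: epoxide-triggered cation–olefin closure of a ten-membered 4,5-epoxy-1(10)-ene lactone (the dilophol → pachydictyol step).
3. Ten-membered ring ⇐ C6–C7 bond (the C1–C10 bond of geranylgeranyl diphosphate) by intramolecular allylation of an epoxy aldehyde; both ring closures are run in one flask from the acyclic chain.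
4. Acyclic chain ⇐ geranyl acetate + allyl Grignard + methyl 2-(bromomethyl)acrylate; a Sharpless epoxide sets C4/C5 and the other centres are relayed from it.
5. Ring order: ten-membered ring first, then the five- and seven-membered rings together.

Assumption: biogenetic (pachydictyane) numbering is used throughout: ring carbons C1–C10 (C1/C5 ring fusion; exocyclic CH2 C19 on C4 and C18 on C10), side chain C11–C17, C20 = methyl on C11. The target is taken as drawn, (1R,3S,5S,6R,7S,9R,11S,12S), with H1 and H5 trans.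

**Route**

Step 1
Reactants: 1 geranyl acetate
Product: 2 (2E,6E)-8-hydroxy-3,7-dimethylocta-2,6-dien-1-yl acetate
Conditions: SeO2 (0.3 equiv), t-BuOOH (2.5 equiv), CH2Cl2, 0 °C → rt
Reagents that add atoms: tert-butyl hydroperoxide, CC(C)(C)OO (oxygen passed on through SeO2, O=[Se]=O)
Why: Sharpless catalytic SeO2 allylic hydroxylation (ene reaction then [2,3]-sigmatropic shift) attacks the (E)-methyl of the electron-rich distal alkene, the acetate deactivating the 2,3-alkene; no stereocentre is formed.

Step 2
Reactants: 2 (2E,6E)-8-hydroxy-3,7-dimethylocta-2,6-dien-1-yl acetate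
Product: 3 (2E,6E)-8-bromo-3,7-dimethylocta-2,6-dien-1-yl acetate
Conditions: CBr4, PPh3, CH2Cl2, 0 °C
Reagents that add atoms: carbon tetrabromide, BrC(Br)(Br)Br
Why: Appel reaction converts the primary allylic alcohol into the bromide under neutral conditions without allylic transposition.

Step 3
Reactants: 3 (2E,6E)-8-bromo-3,7-dimethylocta-2,6-dien-1-yl acetate; 4 allylmagnesium bromide
Product: 6 (2E,6E)-3,7-dimethylundeca-2,6,10-trien-1-ol, via coupled acetate 5 (not isolated)
Conditions: 4 (3.5 equiv), THF, −20 °C → rt; aq. NH4Cl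
Reagents that add atoms: allylmagnesium bromide (4), C=CC[Mg]Br
Why: SN2 allyl–allyl (Wurtz-type) coupling at the primary allylic bromide builds C8–C9 and C7–C8, and the excess Grignard removes the acetate by double addition to the acetyl group; no stereocentre is formed.

Step 4
Reactants: 6 (2E,6E)-3,7-dimethylundeca-2,6,10-trien-1-ol
Product: 7 [(2S,3S)-3-methyl-3-[(3E)-4-methylocta-3,7-dien-1-yl]oxiran-2-yl]methanol
Conditions: Ti(OiPr)4 (10 mol%), L-(+)-diethyl tartrate (12 mol%), t-BuOOH (2 equiv), 4 Å MS, CH2Cl2, −20 °C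
Reagents that add atoms: tert-butyl hydroperoxide, CC(C)(C)OO
Why: Sharpless asymmetric epoxidation touches only the allylic-alcohol alkene, and L-(+)-tartrate gives the (2S,3S)-epoxide, which fixes the future C4 and C5.

Step 5
Reactants: 7 [(2S,3S)-3-methyl-3-[(3E)-4-methylocta-3,7-dien-1-yl]oxiran-2-yl]methanol; 8 methyl 2-(bromomethyl)acrylate
Product: 9 methyl (2Z,6E)-2-(bromomethyl)-9-[(2S,3S)-3-(hydroxymethyl)-2-methyloxiran-2-yl]-6-methylnona-2,6-dienoate
Conditions: 8 (3 equiv), Hoveyda–Grubbs second-generation catalyst (5 mol%), CH2Cl2, 40 °C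
Reagents that add atoms: methyl 2-(bromomethyl)acrylate (8), C=C(CBr)C(=O)OC
Why: Olefin cross-metathesis engages only the monosubstituted terminal alkene (the trisubstituted alkene is inert) and gives the thermodynamic enoate geometry with the chain trans to the ester, i.e. cis to CH2Br.

Step 6
Reactants: 9 methyl (2Z,6E)-2-(bromomethyl)-9-[(2S,3S)-3-(hydroxymethyl)-2-methyloxiran-2-yl]-6-methylnona-2,6-dienoate
Product: 10 methyl (2Z,6E)-2-(bromomethyl)-9-[(2S,3R)-3-formyl-2-methyloxiran-2-yl]-6-methylnona-2,6-dienoate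
Conditions: TEMPO (10 mol%), PhI(OAc)2 (1.2 equiv), CH2Cl2, rt
Reagents that add atoms: none
Why: TEMPO/PhI(OAc)2 oxidation takes the primary epoxy alcohol to the aldehyde without epimerising C5 and leaves the allylic bromide and enoate alone (the descriptor changes only through priorities).

Step 7
Reactants: 10 methyl (2Z,6E)-2-(bromomethyl)-9-[(2S,3R)-3-formyl-2-methyloxiran-2-yl]-6-methylnona-2,6-dienoate
Product: 12 trans-fused (1R,4S,5R,6R,7S)-4-hydroxy-10(18)-ene hydroazulene with cis-fused α-methylene-γ-lactone, via ten-membered epoxy lactone 11 (not isolated)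
Conditions: CrCl2 (6 equiv), THF (2 mM), 10 added over 12 h, rt; then solvent exchange to CH2Cl2 without work-up, BF3·OEt2 (0.5 equiv), 2,6-di-tert-butyl-4-methylpyridine (0.2 equiv), −40 → 0 °C
Reagents that add atoms: none
Why: Proposed new method: a one-flask cyclase-type double ring closure in which divalent chromium turns the allylic bromide into an allylchromium that adds through C7 to the epoxy aldehyde in a chair (Zimmerman–Traxler) transition state (C8 cis to the CH2Cr terminus gives 6,7-syn and hence the cis-lactone; chelation of aldehyde and epoxide oxygens gives 5,6-syn), the alkoxide lactonises, and BF3 then opens the epoxide at C5 with inversion by transannular attack of C1 of the 1(10)-alkene, the cis-lactone being expected to hold the ring in the conformer that gives the trans ring fusion, while the hindered pyridine takes H18 from the C10 cation to give the exocyclic alkene; the closest known reaction types are the Nozaki–Hiyama–Kishi macrocyclisation of 2-(bromomethyl)acrylates onto aldehydes and the Lewis-acid transannular cyclisation of 4,5-epoxygermacranolides to guaianolides.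

Step 8
Reactants: 12 trans-fused 4-hydroxy-10(18)-ene hydroazulene α-methylene lactone
Product: 14 (1R,4S,5R,6R,7S,11S)-4-hydroxy-10(18)-ene hydroazulene α-methyl lactone, via C11-epimeric lactone 13 (not isolated)
Conditions: NaBH4 (1.5 equiv), MeOH, 0 °C; then NaOMe (0.2 equiv), rt
Reagents that add atoms: none
Why: Conjugate (1,4) hydride reduction of the α-methylene-γ-butyrolactone, followed by methoxide equilibration of C11 to the more stable epimer with the methyl on the convex face of the cis-fused lactone (trans to C8), which is the 11S centre.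

Step 9
Reactants: 14 (1R,4S,5R,6R,7S,11S)-4-hydroxy-10(18)-ene hydroazulene α-methyl lactone
Product: 15 (1R,5S,6R,7S,11S)-4(19),10(18)-diene hydroazulene α-methyl lactone
Conditions: SOCl2 (1.5 equiv), pyridine, CH2Cl2, −40 → 0 °C
Reagents that add atoms: none
Why: Dehydration through the chlorosulfite by anti-elimination (E2): H5 is syn to the leaving group and cannot be lost, and pyridine takes the most accessible proton from the C19 methyl to give the exocyclic alkene.

Step 10
Reactants: 15 (1R,5S,6R,7S,11S)-4(19),10(18)-diene hydroazulene α-methyl lactone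
Product: 16 the corresponding C12 lactol (anomer mixture)
Conditions: i-Bu2AlH (1.2 equiv), CH2Cl2, −78 °C; Rochelle salt work-up
Reagents that add atoms: none
Why: DIBAL half-reduction of the lactone stops at the tetrahedral aluminate at −78 °C, and C11 is not epimerised.

Step 11
Reactants: 16 C12 lactol; 17 (−)-B-allyldiisopinocampheylborane
Product: 18 (1R,5S,6R,7S,11S,12S)-6,12-diol with C7 side chain CH(CH3)–CH(OH)–CH2–CH=CH2
Conditions: 17 (2.5 equiv), Et2O, −78 °C → rt; then NaOH, H2O2
Reagents that add atoms: (−)-B-allyldiisopinocampheylborane (17), C=CCB([C@@H]1C[C@@H]2C[C@H]([C@H]1C)C2(C)C)[C@@H]1C[C@@H]2C[C@H]([C@H]1C)C2(C)C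
Why: Brown asymmetric allylboration of the open-chain hydroxy aldehyde through a chair transition state; reagent control is matched with the Felkin–Anh preference of the α-methyl aldehyde and gives the 11,12-syn (12S) carbinol.

Step 12
Reactants: 18 (1R,5S,6R,7S,11S,12S)-6,12-diol
Product: 19 the 12-O-acetate of 18 (6-OH free)
Conditions: Ac2O (1.1 equiv), pyridine, DMAP (5 mol%), CH2Cl2, −20 °C
Reagents that add atoms: acetic anhydride, CC(=O)OC(C)=O
Why: Selective acylation: the C12 hydroxyl (one branched neighbour) reacts much faster than the C6 hydroxyl, which is flanked by two ring methines.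

Step 13
Reactants: 19 12-O-acetate
Product: 21 (3S,9R)-3,6,9-triol 12-acetate with C13–C14 vinyl group, via 3-monool 20 (not isolated)
Conditions: SeO2 (0.5 equiv), t-BuOOH (4 equiv), CH2Cl2, 0 °C → rt
Reagents that add atoms: tert-butyl hydroperoxide, CC(C)(C)OO (oxygen passed on through SeO2, O=[Se]=O)
Why: SeO2 allylic hydroxylation (ene reaction then [2,3]-shift, oxygen on the face that loses H) oxidises the ring CH2 next to each exocyclic methylene (C3, C9; CH2 is preferred over the methines C5 and C1) on the less hindered face (at C3 anti to the C5–C6 bond, at C9 anti to the C7 side chain), and the monosubstituted vinyl group is inert.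

Step 14
Reactants: 21 (3S,9R)-3,6,9-triol 12-acetate with C13–C14 vinyl group; 22 2-methyl-2-butene
Product: 23 CNP0210891.3
Conditions: second-generation Grubbs catalyst (5 mol%), 2-methyl-2-butene/CH2Cl2 (1:1), 40 °C, sealed tube
Reagents that add atoms: 2-methyl-2-butene (22), CC=C(C)C
Why: Olefin cross-metathesis converts the terminal vinyl group into the trisubstituted prenyl alkene, while the 1,1-disubstituted exocyclic methylenes do not react.

**Compound list**

1 | geranyl acetate, (2E)-3,7-dimethylocta-2,6-dien-1-yl acetate | CC(C)=CCC/C(C)=C/COC(C)=O | starting material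
2 | (2E,6E)-8-hydroxy-3,7-dimethylocta-2,6-dien-1-yl acetate | CC(=O)OC/C=C(\C)CC/C=C(\C)CO | intermediate
3 | (2E,6E)-8-bromo-3,7-dimethylocta-2,6-dien-1-yl acetate | CC(=O)OC/C=C(\C)CC/C=C(\C)CBr | intermediate
4 | allylmagnesium bromide | C=CC[Mg]Br | starting material
5 | (2E,6E)-3,7-dimethylundeca-2,6,10-trien-1-yl acetate | CC(=O)OC/C=C(\C)CC/C=C(\C)CCC=C | intermediate (not isolated)
6 | (2E,6E)-3,7-dimethylundeca-2,6,10-trien-1-ol | OC/C=C(\C)CC/C=C(\C)CCC=C | intermediate
7 | [(2S,3S)-3-methyl-3-[(3E)-4-methylocta-3,7-dien-1-yl]oxiran-2-yl]methanol | OC[C@@H]1O[C@@]1(C)CC/C=C(\C)CCC=C | intermediate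
8 | methyl 2-(bromomethyl)acrylate | C=C(CBr)C(=O)OC | starting material
9 | methyl (2Z,6E)-2-(bromomethyl)-9-[(2S,3S)-3-(hydroxymethyl)-2-methyloxiran-2-yl]-6-methylnona-2,6-dienoate | OC[C@@H]1O[C@@]1(C)CC/C=C(\C)CC/C=C(\CBr)C(=O)OC | intermediate
10 | methyl (2Z,6E)-2-(bromomethyl)-9-[(2S,3R)-3-formyl-2-methyloxiran-2-yl]-6-methylnona-2,6-dienoate | O=C[C@@H]1O[C@@]1(C)CC/C=C(\C)CC/C=C(\CBr)C(=O)OC | intermediate
11 | ten-membered epoxy lactone: C1–C10 ring with 1(10)E-alkene, (4S,5S)-epoxide, methyls C19 on C4 and C18 on C10, and a cis-fused α-methylene-γ-butyrolactone C6–O–C12(=O)–C11(=C20H2)–C7 (6R,7S) | C=C1C(=O)O[C@H]2[C@@H]3O[C@@]3(C)CC/C=C(\C)CC[C@@H]12 | intermediate (not isolated)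
12 | (1R,4S,5R,6R,7S)-hydroazulene hydroxy lactone: H1/H5 trans, 4-OH (cis to H5) and 4-CH3, C10=C18H2, cis-fused α-methylene-γ-lactone on C6–C7 | C=C1C(=O)O[C@H]2[C@@H]3[C@@](C)(O)CC[C@H]3C(=C)CC[C@@H]12 | intermediate
13 | (11R)-11,20-dihydro derivative of 12 (C11 methyl cis to C8) | C[C@H]1C(=O)O[C@H]2[C@@H]3[C@@](C)(O)CC[C@H]3C(=C)CC[C@@H]12 | intermediate (not isolated)
14 | (1R,4S,5R,6R,7S,11S)-11,20-dihydro derivative of 12 (C11 methyl trans to C8) | C[C@@H]1C(=O)O[C@H]2[C@@H]3[C@@](C)(O)CC[C@H]3C(=C)CC[C@@H]12 | intermediate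
15 | (1R,5S,6R,7S,11S)-4(19),10(18)-diene hydroazulene with cis-fused α-methyl-γ-lactone (12,6-lactone) | C[C@@H]1C(=O)O[C@H]2[C@@H]3C(=C)CC[C@H]3C(=C)CC[C@@H]12 | intermediate
16 | C12 lactol of 15 (6,12-epoxy-12-ol, anomer mixture) | C[C@@H]1C(O)O[C@H]2[C@@H]3C(=C)CC[C@H]3C(=C)CC[C@@H]12 | intermediate
17 | (−)-B-allyldiisopinocampheylborane [(−)-Ipc2B(allyl), from (+)-α-pinene; commercial solution] | C=CCB([C@@H]1C[C@@H]2C[C@H]([C@H]1C)C2(C)C)[C@@H]1C[C@@H]2C[C@H]([C@H]1C)C2(C)C | starting material
18 | (1R,5S,6R,7S,11S,12S)-trans-hydroazulene-4(19),10(18)-diene-6,12-diol with side chain CH(CH3)–CH(OH)–CH2–CH=CH2 on C7 | C=C1[C@H]2[C@H](O)[C@H]([C@H](C)[C@H](CC=C)O)CCC(=C)[C@@H]2CC1 | intermediate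
19 | 12-O-acetate of 18 | C=C1[C@H]2[C@H](O)[C@H]([C@H](C)[C@H](CC=C)OC(C)=O)CCC(=C)[C@@H]2CC1 | intermediate
20 | (3S)-3-hydroxy derivative of 19 | C=C1[C@H]2[C@H](O)[C@H]([C@H](C)[C@H](CC=C)OC(C)=O)CCC(=C)[C@@H]2C[C@@H]1O | intermediate (not isolated)
21 | (3S,9R)-3,9-dihydroxy derivative of 19 | C=C1[C@H]2[C@H](O)[C@H]([C@H](C)[C@H](CC=C)OC(C)=O)C[C@@H](O)C(=C)[C@@H]2C[C@@H]1O | intermediate
22 | 2-methyl-2-butene | CC=C(C)C | starting material
23 | CNP0210891.3, (1R,3S,5S,6R,7S,9R,11S,12S)-12-acetoxy-pachydictya-4(19),10(18),14-triene-3,6,9-triol | C=C1[C@H]2[C@H](O)[C@H]([C@H](C)[C@H](CC=C(C)C)OC(C)=O)C[C@@H](O)C(=C)[C@@H]2C[C@@H]1O | target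

**Summary**

Total step count: 14. Longest linear sequence: 14 steps, from geranyl acetate 1.

Steps most likely to fail:

Step 7 (one-flask double ring closure; ring-fusion sense and the exocyclic terminus at C10 are not secured by precedent). The fallback sets out from 11, isolated by aqueous work-up after the chromium stage, and comes back at 15. NaBH4 in MeOH followed by NaOMe gives the 11,20-dihydro epoxy macrolactone F1. Cp2TiCl (trivalent titanium, from Cp2TiCl2 and Mn) opens the epoxide homolytically at C4 and takes a hydrogen atom from C19, giving the C5 allylic alcohol F2 with the C4=C19 methylene. ClCO2Me and pyridine give the methyl carbonate F3. Pd(PPh3)4 (zerovalent palladium) with AcOH at 80 °C then forms C1–C5 by a transannular palladium-ene reaction: ionisation anti to the carbonate, syn insertion of the 1(10)-alkene and β-hydride elimination from C18. This gives 15 with both exocyclic alkenes in place and avoids both the C10 cation and the tertiary alcohol.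

Step 9 (regiochemistry of the dehydration; the 3-ene may dominate). The fallback sets out from 14 and comes back at 15. POCl3 in pyridine is used to make the endocyclic 3-ene F4 on purpose (Zaitsev anti-elimination of H3). A contra-thermodynamic positional isomerisation under photochemical hydrogen-atom-transfer catalysis ((Bu4N)4W10O32, Co(dmgH)2(py)Cl, 390 nm) then moves the double bond out to C4=C19.

Step 13 (facial selectivity of the twofold SeO2 hydroxylation). The fallback sets out from 19 and comes back at 21. If SeO2 places the oxygens on the other faces, the product is the 3,9-bis-epimer F5. MnO2 oxidises its two allylic alcohols (not the saturated 6-OH) to the cross-conjugated dienone F6. Luche reduction (NaBH4, CeCl3·7H2O, MeOH, −78 °C) then delivers hydride from the faces SeO2 had used and inverts both carbinols to give 21.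

**Further compounds**

F1 | step 7 | (11S)-11,20-dihydro derivative of epoxy macrolactone 11 | C[C@@H]1C(=O)O[C@H]2[C@@H]3O[C@@]3(C)CC/C=C(\C)CC[C@@H]12
F2 | step 7 | ten-membered C5 allylic alcohol with C4=C19 methylene, 1(10)E-alkene and cis-fused α-methyl lactone | C[C@@H]1C(=O)O[C@H]2[C@H](O)C(=C)CC/C=C(\C)CC[C@@H]12
F3 | step 7 | methyl carbonate of F2 | C[C@@H]1C(=O)O[C@H]2[C@H](OC(=O)OC)C(=C)CC/C=C(\C)CC[C@@H]12
F4 | step 9 | 3-ene isomer of 15 (C3=C4 with C19 methyl, C10=C18H2) | C[C@@H]1C(=O)O[C@H]2[C@@H]3C(C)=CC[C@H]3C(=C)CC[C@@H]12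
F5 | step 13 | (3R,9S)-bis-epimer of 21 | C=C1[C@H]2[C@H](O)[C@H]([C@H](C)[C@H](CC=C)OC(C)=O)C[C@H](O)C(=C)[C@@H]2C[C@H]1O
F6 | step 13 | 3,9-dione of 21 (6-OH and 12-OAc kept) | C=C1[C@H]2[C@H](O)[C@H]([C@H](C)[C@H](CC=C)OC(C)=O)CC(=O)C(=C)[C@@H]2CC1=O
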